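**Retrosynthetic overview**

1. The C5–Br bond is made last, by hydrogen-atom-transfer hydrogenation of a C5=C6 vinyl bromide derived from the C5 ketone; the C8 carbinol comes from MeMgBr addition to the C8 ketone.
2. Key bond C14–C1: the C14 ketone is converted into a samarium ketyl (carbonyl carbon as nucleophile) that adds to the β-carbon C1 of a C1=C2 vinyl sulfone. This closes ring C (the norbornane) and sets the C1 quaternary centre and the C14 carbinol; the sulfone is then removed.
3. Ring B, the C4 quaternary centre and both ring A oxygens come from a Diels–Alder reaction of 2-(phenylsulfanyl)diene 12 with 2-methylcyclohex-2-ene-1,4-dione 14.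
4. Diene 12 comes from vinyl triflate 8 and α-metallated phenyl vinyl sulfide; 8 comes from cyclopentenone 6, made by Pd-allylic alkylation of (1R,4S)-cis-4-acetoxycyclopent-2-en-1-ol with methyl 4-methyl-3-oxopentanoate.
5. Ring order: D (bought), A (bought as an enone), B (Diels–Alder), C (ketyl cyclization).

Assumption: locants C1–C15 are those of the target named as (1R,4S,5S,8R,9S,10S,12R,14R)-5-bromo-4,8-dimethyl-14-(propan-2-yl)tetracyclo[10.2.1.0(1,10).0(4,9)]pentadecane-8,14-diol. Ring A = C4–C9; ring B = C1–C4, C9, C10; ring C = C1, C12–C15; ring D = C1, C10–C12, C15. Compounds 1, 2, 9 and 13 are bought.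

**Route**

Step 1
Reactants: 1 (1R,4S)-cis-4-acetoxycyclopent-2-en-1-ol; 2 methyl 4-methyl-3-oxopentanoate
Product: 3 methyl 2-[(1S,4R)-4-hydroxycyclopent-2-en-1-yl]-4-methyl-3-oxopentanoate (both C2 epimers)
Conditions: Pd(PPh3)4 (3 mol %), Cs2CO3, THF, 23 °C
Reagents that add atoms: none
Why: Tsuji–Trost allylic alkylation: zerovalent palladium ionizes the acetate with inversion and the soft enolate attacks the allyl terminus remote from OH anti to palladium, so the new C–C bond forms with net retention (cis to OH) and fixes the future C12 centre.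

Step 2
Reactants: 3 methyl 2-[(1S,4R)-4-hydroxycyclopent-2-en-1-yl]-4-methyl-3-oxopentanoate
Product: 5 1-[(1R,4R)-4-hydroxycyclopent-2-en-1-yl]-3-methylbutan-2-one, via β-keto acid 4 (not isolated)
Conditions: LiOH, THF–H2O, 0 → 23 °C; then 1 M HCl to pH 3, 45 °C
Reagents that add atoms: none
Why: Ester saponification followed by thermal decarboxylation of the β-keto acid removes the epimeric α-carbon stereocentre and leaves the ring centres untouched.

Step 3
Reactants: 5 1-[(1R,4R)-4-hydroxycyclopent-2-en-1-yl]-3-methylbutan-2-one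
Product: 6 (4S)-4-(3-methyl-2-oxobutyl)cyclopent-2-en-1-one
Conditions: MnO2, CH2Cl2, 23 °C
Reagents that add atoms: none
Why: Allylic alcohol oxidation with MnO2 is neutral and selective, so the γ-stereocentre is not epimerized.

Step 4
Reactants: 6 (4S)-4-(3-methyl-2-oxobutyl)cyclopent-2-en-1-one
Product: 8 (4R)-4-(3-methyl-2-oxobutyl)cyclopent-1-en-1-yl trifluoromethanesulfonate, via triethylsilyl enol ether 7 (not isolated)
Conditions: Et3SiH, RhCl(PPh3)3 (1 mol %), toluene, 50 °C; then CsF, PhNTf2, DME, 23 °C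
Reagents that add atoms: N-phenylbis(trifluoromethanesulfonimide), O=S(=O)(N(c1ccccc1)S(=O)(=O)C(F)(F)F)C(F)(F)F
Why: Rh-catalysed 1,4-hydrosilylation of the enone gives the enol ether regiospecifically on the side away from the side chain without touching the isolated hindered ketone, and fluoride-released enolate is trapped by PhNTf2 before it can equilibrate.

Step 5
Reactants: 8 (4R)-4-(3-methyl-2-oxobutyl)cyclopent-1-en-1-yl trifluoromethanesulfonate; 9 phenyl vinyl sulfide
Product: 12 3-methyl-1-{(1R)-3-[1-(phenylsulfanyl)ethenyl]cyclopent-3-en-1-yl}butan-2-one, via 1-(phenylsulfanyl)ethenyllithium 10 (not isolated), via 1-(phenylsulfanyl)ethenylzinc chloride 11 (not isolated)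
Conditions: 9, sec-BuLi, THF–HMPA, −78 °C; ZnCl2; then 8, Pd(PPh3)4 (5 mol %), THF, 23 → 50 °C
Reagents that add atoms: none
Why: Negishi cross-coupling of the vinyl triflate with the α-metallated vinyl sulfide gives the 2-(phenylsulfanyl)diene, and the organozinc tolerates the ketone.

Step 6
Reactants: 13 2-methylcyclohex-2-en-1-one
Product: 14 2-methylcyclohex-2-ene-1,4-dione
Conditions: Pd(OH)2/C (5 mol %), t-BuOOH, K2CO3 (cat.), CH2Cl2, 4 °C
Reagents that add atoms: tert-butyl hydroperoxide, CC(C)(C)OO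
Why: Pd-catalysed allylic oxidation of the enone γ-CH2 with t-BuOOH gives the enedione, which is used at once to avoid tautomerization to the hydroquinone.

Step 7
Reactants: 12 3-methyl-1-{(1R)-3-[1-(phenylsulfanyl)ethenyl]cyclopent-3-en-1-yl}butan-2-one; 14 2-methylcyclohex-2-ene-1,4-dione
Product: 15 cis-fused tricyclic vinyl sulfide trione (rings A/B/D; C1=C2 bearing SPh on C2; ketones at C5 C8 C14; C4-methyl C9-H C10-H all cis; C4 C10 C12 as in the target)
Conditions: BF3·OEt2 (1.0 equiv), CH2Cl2, −78 → −40 °C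
Reagents that add atoms: none
Why: Lewis-acid-promoted endo Diels–Alder reaction: BF3 on the less hindered carbonyl makes the methyl-bearing carbon the electrophilic terminus, which bonds to the CH2 terminus that the 2-SPh group makes nucleophilic (C3–C4 and C9–C10 formed); the enedione adds to the cyclopentene face opposite the C12 side chain (sets C10) and the endo rule sets C4 relative to C10, leaving C9 cis for later correction.

Step 8
Reactants: 15 cis-fused tricyclic vinyl sulfide trione
Product: 17 cis-fused tricyclic vinyl sulfone trione (SO2Ph on C2; otherwise as 15), via vinyl sulfoxide 16 (not isolated)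
Conditions: mCPBA (2.2 equiv), NaHCO3, CH2Cl2, −20 → 0 °C
Reagents that add atoms: 3-chloroperoxybenzoic acid, OOC(=O)c1cccc(Cl)c1
Why: Sulfide-to-sulfone oxidation is far faster than epoxidation of the deactivated alkene or Baeyer–Villiger oxidation at or below 0 °C.

Step 9
Reactants: 17 cis-fused tricyclic vinyl sulfone trione
Product: 19 trans-fused tetracyclic 14-hydroxy-2-(phenylsulfonyl)-5,8-dione (C14–C1 bond formed; C1 C4 C9 C10 C12 C14 as in the target; C2 epimers), via cis-fused cyclized sulfone 18 (not isolated)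
Conditions: SmI2 (3 equiv), MeOH (10 equiv), THF, −78 → 0 °C; then NaOMe, MeOH, 23 °C
Reagents that add atoms: none
Why: SmI2 ketyl–olefin cyclization (5-exo-trig), in which the C14 ketyl adds to the vinyl sulfone β-carbon C1 (two normally electrophilic carbons joined), is the only mode open because the C12 tether reaches one face of C1 and attack at C2 would be anti-Bredt. Trivalent samarium bridging the ketyl oxygen and a sulfonyl oxygen (the sulfonyl on C2 is cis to C15) places O exo and isopropyl endo, away from PhSO2 (sets C1 and 14R). Without HMPA the C5 and C8 ketones are not reduced, and NaOMe then epimerizes C9 to the trans fusion, driven by loss of the syn-axial C8/C15 contact in the locked ring B.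

Step 10
Reactants: 19 trans-fused tetracyclic 14-hydroxy-2-(phenylsulfonyl)-5,8-dione
Product: 20 8,14-dihydroxy-4,8-dimethyl-2-(phenylsulfonyl)-14-(propan-2-yl)tetracyclo[10.2.1.0(1,10).0(4,9)]pentadecan-5-one (8R; C2 epimers)
Conditions: MeMgBr (4 equiv), CeCl3, THF, −78 °C
Reagents that add atoms: methylmagnesium bromide, C[Mg]Br
Why: Grignard (organocerium) addition is chemoselective for the C8 ketone because the C5 ketone is neopentyl, and the axial face of C8 is blocked by the syn-axial C4 methyl, so methyl enters equatorially and the hydroxyl ends axial (8R).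

Step 11
Reactants: 20 8,14-dihydroxy-4,8-dimethyl-2-(phenylsulfonyl)-14-(propan-2-yl)tetracyclo[10.2.1.0(1,10).0(4,9)]pentadecan-5-one
Product: 21 (1R,4S,8R,9S,10S,12R,14R)-8,14-dihydroxy-4,8-dimethyl-14-(propan-2-yl)tetracyclo[10.2.1.0(1,10).0(4,9)]pentadecan-5-one
Conditions: Mg turnings, MeOH, 23 → 50 °C
Reagents that add atoms: none
Why: Reductive desulfonylation by electron transfer from magnesium cleaves the alkyl C–S bond and turns C2 into CH2, while the hindered C5 ketone and the tertiary alcohols are inert.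

Step 12
Reactants: 21 (1R,4S,8R,9S,10S,12R,14R)-8,14-dihydroxy-4,8-dimethyl-14-(propan-2-yl)tetracyclo[10.2.1.0(1,10).0(4,9)]pentadecan-5-one
Product: 23 (1R,4S,8R,9S,10S,12R,14R)-5-bromo-4,8-dimethyl-14-(propan-2-yl)tetracyclo[10.2.1.0(1,10).0(4,9)]pentadec-5-ene-8,14-diol, via C5 hydrazone 22 (not isolated)
Conditions: N2H4·H2O, Et3N, EtOH, 80 °C; concentrate; then NBS, pyridine, 0 °C
Reagents that add atoms: N-bromosuccinimide, O=C1CCC(=O)N1Br
Why: Barton-type vinyl halide synthesis: the hydrazone is oxidized to the diazo compound, brominated, and loses N2 and the only available α-proton (C6) to give the vinyl bromide, a sequence that works on neopentyl ketones next to quaternary centres.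

Step 13
Reactants: 23 (1R,4S,8R,9S,10S,12R,14R)-5-bromo-4,8-dimethyl-14-(propan-2-yl)tetracyclo[10.2.1.0(1,10).0(4,9)]pentadec-5-ene-8,14-diol
Product: 24 (1R,4S,5S,8R,9S,10S,12R,14R)-5-bromo-4,8-dimethyl-14-(propan-2-yl)tetracyclo[10.2.1.0(1,10).0(4,9)]pentadecane-8,14-diol (CNP0362628.1)
Conditions: Mn(dpm)3 (10 mol %), PhSiH3, t-BuOOH, i-PrOH, 23 °C
Reagents that add atoms: none
Why: Hydrogen-atom-transfer hydrogenation: H adds first to C6 to give the bromine-stabilized C5 radical, and the second H is delivered along the axial trajectory on the face opposite the C4 methyl, so bromine ends equatorial (5S, the thermodynamic epimer) without C–Br cleavage.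

**Compound list**

1 | (1R,4S)-cis-4-acetoxycyclopent-2-en-1-ol | CC(=O)O[C@@H]1C=C[C@H](O)C1 | starting material
2 | methyl 4-methyl-3-oxopentanoate | COC(=O)CC(=O)C(C)C | starting material
3 | methyl 2-[(1S,4R)-4-hydroxycyclopent-2-en-1-yl]-4-methyl-3-oxopentanoate | COC(=O)C(C(=O)C(C)C)[C@@H]1C=C[C@H](O)C1 | intermediate
4 | 2-[(1S,4R)-4-hydroxycyclopent-2-en-1-yl]-4-methyl-3-oxopentanoic acid | OC(=O)C(C(=O)C(C)C)[C@@H]1C=C[C@H](O)C1 | intermediate
5 | 1-[(1R,4R)-4-hydroxycyclopent-2-en-1-yl]-3-methylbutan-2-one | CC(C)C(=O)C[C@@H]1C=C[C@H](O)C1 | intermediate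
6 | (4S)-4-(3-methyl-2-oxobutyl)cyclopent-2-en-1-one | CC(C)C(=O)C[C@@H]1C=CC(=O)C1 | intermediate
7 | triethyl{[(4R)-4-(3-methyl-2-oxobutyl)cyclopent-1-en-1-yl]oxy}silane | CC(C)C(=O)C[C@@H]1CC=C(O[Si](CC)(CC)CC)C1 | intermediate
8 | (4R)-4-(3-methyl-2-oxobutyl)cyclopent-1-en-1-yl trifluoromethanesulfonate | CC(C)C(=O)C[C@@H]1CC=C(OS(=O)(=O)C(F)(F)F)C1 | intermediate
9 | phenyl vinyl sulfide | C=CSc1ccccc1 | starting material
10 | 1-(phenylsulfanyl)ethenyllithium | [Li]C(=C)Sc1ccccc1 | intermediate
11 | 1-(phenylsulfanyl)ethenylzinc chloride | Cl[Zn]C(=C)Sc1ccccc1 | intermediate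
12 | 3-methyl-1-{(1R)-3-[1-(phenylsulfanyl)ethenyl]cyclopent-3-en-1-yl}butan-2-one | CC(C)C(=O)C[C@@H]1CC=C(C1)C(=C)Sc2ccccc2 | intermediate
13 | 2-methylcyclohex-2-en-1-one | CC1=CCCCC1=O | starting material
14 | 2-methylcyclohex-2-ene-1,4-dione | CC1=CC(=O)CCC1=O | intermediate
15 | cis-fused tricyclic vinyl sulfide trione (Diels–Alder adduct) | CC(C)C(=O)C[C@@H]2C[C@H]3[C@@H]4[C@](C)(CC(Sc5ccccc5)=C3C2)C(=O)CCC4=O | intermediate
16 | corresponding vinyl sulfoxide | CC(C)C(=O)C[C@@H]2C[C@H]3[C@@H]4[C@](C)(CC(S(=O)c5ccccc5)=C3C2)C(=O)CCC4=O | intermediate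
17 | cis-fused tricyclic vinyl sulfone trione | CC(C)C(=O)C[C@@H]2C[C@H]3[C@@H]4[C@](C)(CC(S(=O)(=O)c5ccccc5)=C3C2)C(=O)CCC4=O | intermediate
18 | cis-fused cyclized sulfone (C9 epimer of 19) | CC(C)[C@]1(O)C[C@@H]2C[C@H]3[C@@H]4[C@](C)(CC(S(=O)(=O)c5ccccc5)[C@@]31C2)C(=O)CCC4=O | intermediate
19 | trans-fused tetracyclic 14-hydroxy-2-(phenylsulfonyl)-5,8-dione | CC(C)[C@]1(O)C[C@@H]2C[C@H]3[C@H]4[C@](C)(CC(S(=O)(=O)c5ccccc5)[C@@]31C2)C(=O)CCC4=O | intermediate
20 | 8,14-dihydroxy-2-(phenylsulfonyl)-5-ketone | CC(C)[C@]1(O)C[C@@H]2C[C@H]3[C@H]4[C@](C)(CC(S(=O)(=O)c5ccccc5)[C@@]31C2)C(=O)CC[C@@]4(C)O | intermediate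
21 | (1R,4S,8R,9S,10S,12R,14R)-8,14-dihydroxy-4,8-dimethyl-14-(propan-2-yl)tetracyclo[10.2.1.0(1,10).0(4,9)]pentadecan-5-one | CC(C)[C@]1(O)C[C@@H]2C[C@H]3[C@H]4[C@](C)(CC[C@@]31C2)C(=O)CC[C@@]4(C)O | intermediate
22 | C5 hydrazone of 21 | CC(C)[C@]1(O)C[C@@H]2C[C@H]3[C@H]4[C@](C)(CC[C@@]31C2)C(=NN)CC[C@@]4(C)O | intermediate
23 | (1R,4S,8R,9S,10S,12R,14R)-5-bromo-4,8-dimethyl-14-(propan-2-yl)tetracyclo[10.2.1.0(1,10).0(4,9)]pentadec-5-ene-8,14-diol | CC(C)[C@]1(O)C[C@@H]2C[C@H]3[C@H]4[C@](C)(CC[C@@]31C2)C(Br)=CC[C@@]4(C)O | intermediate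
24 | (1R,4S,5S,8R,9S,10S,12R,14R)-5-bromo-4,8-dimethyl-14-(propan-2-yl)tetracyclo[10.2.1.0(1,10).0(4,9)]pentadecane-8,14-diol | CC(C)[C@]1(O)C[C@@H]2C[C@H]3[C@H]4[C@](C)(CC[C@@]31C2)[C@@H](Br)CC[C@@]4(C)O | target

**Step count**

Total: 13 steps. Longest linear sequence: 12 steps (steps 1–5 and 7–13, from 1 to 24); step 6 is a one-step side branch.

**Three steps most likely to fail**

Step 7 (Diels–Alder). Enedione 14 can tautomerize to methylhydroquinone, and the regiochemistry and face selectivity rest on BF3 control and on the single C12 substituent. Fallback: setting out from diene 12, heat it with commercial 2-methoxy-5-methyl-1,4-benzoquinone, whose methoxy-bearing double bond is deactivated and whose methyl-bearing carbon is the most electrophilic, to give the methoxy enedione adduct F1. Zn/AcOH saturates the enedione double bond to give the α-methoxy dione F2, and SmI2/MeOH at −78 °C cleaves the α-methoxy ketone C–O bond, which returns to 15.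

Step 9 (ketyl cyclization). The acceptor carbon is fully substituted and the C14 configuration depends on the samarium–sulfone chelate. Fallback: setting out from triflate 8, Stille coupling with tributyl(vinyl)stannane (Pd(PPh3)4, LiCl) gives the sulfur-free diene F3, and the BF3 Diels–Alder reaction with 14 gives the trisubstituted-alkene adduct F4. Fe(acac)3/PhSiH3 in EtOH then generates the tertiary C1 radical by hydrogen-atom transfer; it adds to the C14 carbonyl (reductive olefin–ketone coupling, the radical now on the other partner), and NaOMe epimerization gives the tetracyclic hydroxy dione F5. MeMgBr/CeCl3 on F5 comes back to the route at 21.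

Step 13 (vinyl bromide hydrogenation). Hydrogen-atom addition at C5 instead of C6 would lead to loss of bromine. Fallback: setting out from hydrazone 22, CuBr2/LiOt-Bu gives the geminal dibromide F6, and one equivalent of Bu3SnH with Et3B/air at −78 °C removes one bromine through the same C5 radical, with hydrogen again delivered anti to the C4 methyl; this arrives at 24.

**Further compounds**

F1 | step 7 | methoxy enedione Diels–Alder adduct (C7-OMe; C6=C7; otherwise as 15) | CC(C)C(=O)C[C@@H]2C[C@H]3[C@@H]4[C@](C)(CC(Sc5ccccc5)=C3C2)C(=O)C=C(OC)C4=O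
F2 | step 7 | α-methoxy dione (C7-OMe; C7 epimers; otherwise as 15) | CC(C)C(=O)C[C@@H]2C[C@H]3[C@@H]4[C@](C)(CC(Sc5ccccc5)=C3C2)C(=O)CC(OC)C4=O
F3 | step 9 | 1-[(1R)-3-ethenylcyclopent-3-en-1-yl]-3-methylbutan-2-one | CC(C)C(=O)C[C@@H]1CC=C(C=C)C1
F4 | step 9 | cis-fused tricyclic C1=C2 alkene trione (15 without SPh) | CC(C)C(=O)C[C@@H]2C[C@H]3[C@@H]4[C@](C)(CC=C3C2)C(=O)CCC4=O
F5 | step 9 | trans-fused tetracyclic 14-hydroxy-5,8-dione (19 without sulfonyl) | CC(C)[C@]1(O)C[C@@H]2C[C@H]3[C@H]4[C@](C)(CC[C@@]31C2)C(=O)CCC4=O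
F6 | step 13 | 5,5-dibromo diol | CC(C)[C@]1(O)C[C@@H]2C[C@H]3[C@H]4[C@](C)(CC[C@@]31C2)C(Br)(Br)CC[C@@]4(C)O
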